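The route rests on opening ring B between C5 and C6. The feature exploited is the γ-oxygenated enone of ring B (C5 carbinol, C6=C7 alkene, C8 ketone), the retron of a C6 vinyl-metal adding to a C5 aldehyde. One intramolecular Nozaki–Hiyama–Kishi reaction forms the C5–C6 bond, closes the seven-membered ring onto a finished ring A and sets the C5 carbinol. Its precursor is a cyclopentane bearing the C1 acetate, the silylated C3 isopropyl carbinol, a formyl group on C4 and, on quaternary C10, a CH2–CO–C(CH3)=CHI arm with Z geometry. Absolute configuration is relayed from commercial (S)-4-silyloxycyclopent-2-enone, whose oxygen is later expelled.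

Key step: step 17

Remark: locants C1–C10 are those of the target in every compound (ring A = C1, C2, C3, C4, C10; ring B = C4 to C10); β is the face of ring A that carries the C10 methyl group, α the opposite face.
Remark: the key-step precursor and product were re-derived from the target and needed no change of constitution or configuration; the vinyl iodide has to be Z (iodine cis to C8) so that the alkene ends up cis inside ring B.
Remark: (S)-4-(tert-butyldimethylsilyloxy)cyclopent-2-en-1-one is taken as the commercial enantiopure starting material; its silyloxy carbon becomes C3.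

Step 1
Reactants: 1 (S)-4-(tert-butyldimethylsilyloxy)cyclopent-2-en-1-one; 2 iodine
Product: 3 (S)-4-(tert-butyldimethylsilyloxy)-2-iodocyclopent-2-en-1-one
Conditions: I2, pyridine/CH2Cl2, 0 °C → rt
Reagents that add atoms: iodine, II
Why: Pyridine-mediated α-iodination of a β-unsubstituted enone (conjugate addition of pyridine, iodination of the enolate, elimination) should leave the C3 silyl ether and its configuration untouched.

Step 2
Reactants: 3 (S)-4-(tert-butyldimethylsilyloxy)-2-iodocyclopent-2-en-1-one; 4 methylzinc chloride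
Product: 5 (S)-4-(tert-butyldimethylsilyloxy)-2-methylcyclopent-2-en-1-one
Conditions: MeZnCl, Pd(PPh3)4 (5 mol %), THF, 0 °C → rt
Reagents that add atoms: methylzinc chloride, C[Zn]Cl
Why: Negishi coupling of a 2-iodo enone with an alkylzinc halide runs at room temperature without added base, so the β-silyloxy group should not be eliminated.

Step 3
Reactants: 5 (S)-4-(tert-butyldimethylsilyloxy)-2-methylcyclopent-2-en-1-one; 6 vinylmagnesium bromide; 7 chlorotrimethylsilane
Product: 8 ring A silyl enol ether (C1–OSiMe3, C1=C10, 4β-vinyl, 3α-OTBS)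
Conditions: CH2=CHMgBr, CuBr·SMe2 (10 mol %), Me3SiCl, THF, −78 °C; Et3N quench
Reagents that add atoms: vinylmagnesium bromide, C=C[Mg]Br; chlorotrimethylsilane, C[Si](C)(C)Cl
Why: Copper-catalysed conjugate addition accelerated by Me3SiCl should deliver the vinyl group anti to the C3 silyloxy group (the usual trans addition to 4-silyloxycyclopentenones), which sets C4 (vinyl β) and fixes the C1–C10 enolate as its silyl ether.

Step 4
Reactants: 8 ring A silyl enol ether; 9 prenyl bromide (1-bromo-3-methylbut-2-ene)
Product: 12 (4R,5S)-5-methyl-5-(3-methylbut-2-en-1-yl)-4-vinylcyclopent-2-en-1-one, via lithium enolate 10 (not isolated), via β-silyloxy ketone 11 (not isolated)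
Conditions: MeLi, THF, 0 °C → rt; prenyl bromide, DMPU, −78 → −20 °C; then DBU, 0 °C, short
Reagents that add atoms: 1-bromo-3-methylbut-2-ene, CC(C)=CCBr
Why: Enolate alkylation by the reactive allylic bromide should occur on the face opposite the neighbouring C4 vinyl group (sets quaternary C10: methyl β, prenyl α), and DBU then expels the β-silanolate by an E1cB elimination to give the C2=C3 enone.

Step 5
Reactants: 12 ring A enone; 13 isopropylmagnesium chloride; 7 chlorotrimethylsilane
Product: 14 ring A silyl enol ether (C1–OSiMe3, C1=C2, 3α-isopropyl)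
Conditions: i-PrMgCl, CuBr·SMe2 (10 mol %), Me3SiCl, THF, −78 °C; Et3N quench
Reagents that add atoms: isopropylmagnesium chloride, CC(C)[Mg]Cl; chlorotrimethylsilane, C[Si](C)(C)Cl
Why: Copper-catalysed conjugate addition places the isopropyl group on C3 (anti to the C4 vinyl group, a centre that is erased in step 6) and traps the enolate as its silyl ether.

Step 6
Reactants: 14 ring A silyl enol ether
Product: 15 (4R,5S)-3-isopropyl-5-methyl-5-(3-methylbut-2-en-1-yl)-4-vinylcyclopent-2-en-1-one
Conditions: Pd(OAc)2 (1.1 equiv), MeCN, rt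
Reagents that add atoms: none
Why: Saegusa–Ito oxidation: the palladium enolate can undergo β-hydride elimination only toward C3 because C10 is quaternary, which returns the enone with the isopropyl group on C3.

Step 7
Reactants: 15 β-isopropyl enone; 16 hydrogen peroxide
Product: 17 2α,3α-epoxy ketone
Conditions: 30 % H2O2, NaOH (aq., substoichiometric), MeOH, −10 → 0 °C
Reagents that add atoms: hydrogen peroxide, OO
Why: Weitz–Scheffer epoxidation: hydroperoxide should add to C3 from the α face, opposite the adjacent C4 vinyl group, which sets the C3 oxygen α and the isopropyl group β, and low temperature limits deprotonation at C4 as in epoxidations of 4-alkenylcyclopent-2-enones.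

Step 8
Reactants: 17 2α,3α-epoxy ketone
Product: 18 β-hydroxy ketone (3α-OH, 3β-isopropyl)
Conditions: SmI2 (2.5 equiv), THF/MeOH, −78 °C
Reagents that add atoms: none
Why: Samarium diiodide reduction of an α,β-epoxy ketone cleaves the C2–O bond through the ketyl and protonation of the samarium enolate leaves the tertiary C3 alcohol with its configuration unchanged.

Step 9
Reactants: 18 β-hydroxy ketone
Product: 19 anti diol (1β-OH, 3α-OH)
Conditions: Me4NBH(OAc)3, MeCN/AcOH, −30 → 0 °C
Reagents that add atoms: none
Why: Saksena–Evans reduction: the C3 alkoxide binds the acetoxyborohydride and delivers hydride to the α face of the C1 ketone, which should give the 1,3-anti diol (C1–OH β), as known for cyclic β-hydroxy ketones directed by tertiary alcohols.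

Step 10
Reactants: 19 anti diol; 7 chlorotrimethylsilane; 20 triethylsilyl trifluoromethanesulfonate
Product: 23 C3 triethylsilyl ether with free 1β-OH, via C1 trimethylsilyl ether 21 (not isolated), via mixed bis-silyl ether 22 (not isolated)
Conditions: Me3SiCl (1.1 equiv), Et3N, CH2Cl2, −20 °C; Et3SiOTf, 0 °C → rt; then MeOH, citric acid, rt
Reagents that add atoms: triethylsilyl trifluoromethanesulfonate, CC[Si](CC)(CC)OS(=O)(=O)C(F)(F)F
Why: Transient protection: the secondary C1 alcohol is masked as its labile trimethylsilyl ether, the hindered tertiary C3 alcohol is then silylated by the silyl triflate, and mild acidic methanolysis removes only the trimethylsilyl group.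

Step 11
Reactants: 23 C3 triethylsilyl ether; 24 3-chloroperbenzoic acid
Product: 26 C8 aldehyde (10α-CH2CHO arm), via prenyl epoxide 25 (not isolated)
Conditions: mCPBA (1.05 equiv), CH2Cl2, 0 °C; then H5IO6, THF/H2O, 0 °C
Reagents that add atoms: 3-chloroperbenzoic acid, OOC(=O)c1cccc(Cl)c1
Why: Prilezhaev epoxidation should take the electron-rich trisubstituted prenyl alkene far faster than the hindered monosubstituted vinyl group, and periodic acid then hydrolyses and cleaves the epoxide to the aldehyde and acetone.

Step 12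
Reactants: 26 C8 aldehyde; 27 ethynylmagnesium bromide
Product: 28 propargylic alcohol (C8 epimers)
Conditions: HC≡CMgBr (3 equiv), THF, −78 → 0 °C; aq. NH4Cl
Reagents that add atoms: ethynylmagnesium bromide, C#C[Mg]Br
Why: Grignard 1,2-addition of the acetylide to the aldehyde (one equivalent is consumed by the C1 hydroxyl) gives a C8 carbinol whose configuration is irrelevant because C8 is oxidised in step 14.

Step 13
Reactants: 28 propargylic alcohol; 29 methylmagnesium bromide; 2 iodine
Product: 31 (Z)-iodo allylic alcohol (C8 epimers), via alkenylmagnesium chelate 30 (not isolated)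
Conditions: MeMgBr (6 equiv), CuI (0.2 equiv), Et2O/THF, −20 °C → rt; then I2, −78 → 0 °C
Reagents that add atoms: methylmagnesium bromide, C[Mg]Br; iodine, II
Why: Copper-catalysed anti-carbomagnesiation of a propargylic magnesium alkoxide puts methyl on C7 and magnesium on C6 inside a five-membered alkoxide chelate, so that iodinolysis with retention should give the Z iodoalkene with iodine cis to C8.

Step 14
Reactants: 31 (Z)-iodo allylic alcohol
Product: 32 (Z)-β-iodo enone with free 1β-OH
Conditions: MnO2 (activated, excess), CH2Cl2, rt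
Reagents that add atoms: none
Why: Allylic oxidation with MnO2 should convert only the C8 alcohol and leave the saturated, hindered C1 alcohol and the alkene geometry untouched.

Step 15
Reactants: 32 (Z)-β-iodo enone; 33 acetic anhydride
Product: 34 C1 acetate
Conditions: Ac2O, i-Pr2NEt, DMAP (5 mol %), CH2Cl2, 0 °C → rt
Reagents that add atoms: acetic anhydride, CC(=O)OC(C)=O
Why: DMAP-catalysed acylation of the secondary C1 alcohol with a hindered stoichiometric base keeps nucleophilic amines that could attack the β-iodo enone to a catalytic amount.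

Step 16
Reactants: 34 C1 acetate; 35 ozone
Product: 37 ring A aldehyde with Z β-iodo enone arm, via ozonide 36 (not isolated)
Conditions: O3/O2, CH2Cl2, −78 °C (stopped at the first blue tint); then PPh3, −78 °C → rt
Reagents that add atoms: ozone, [O-][O+]=O
Why: Ozonolysis with reductive work-up should cleave the isolated vinyl group while the electron-poor iodo enone alkene stays intact, and the neutral phosphine work-up preserves the configuration at C4.

Step 17
Reactants: 37 ring A aldehyde with Z β-iodo enone arm
Product: 40 bicyclic γ-hydroxy enone (5α-OH, C3 triethylsilyl ether), via vinylchromium species 38 (not isolated), via chromium alkoxide 39 (not isolated)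
Conditions: CrCl2 (10 equiv), NiCl2 (0.1 equiv), degassed DMSO, rt, 0.002 M, slow addition of 37; aqueous work-up
Reagents that add atoms: none
Why: NiCl2 is reduced by CrCl2 to zerovalent nickel, which inserts into the C6–I bond with retention, and transmetalation to trivalent chromium gives vinylchromium 38, which adds to the C5 aldehyde to form alkoxide 39, hydrolysed on work-up. The closest known reaction type is the intramolecular Nozaki–Hiyama–Kishi coupling of vinyl iodides, β-iodo enoates and β-iodo enones with aldehydes for medium rings. Ring B closes in a 7-exo-trig mode, helped by the Z alkene that holds C5 and C8 on the same side and by the quaternary C10 (Thorpe–Ingold effect). The new C5 centre is controlled by the ring A stereocentres: in a chair-like transition state C6 approaches anti to the C3–C4 bond and the chromium-bound oxygen lies pseudo-equatorial on the α face, away from the axial C10 methyl group and the C3 isopropyl group, which places the hydroxyl cis to C4–H. The step needs addition to the aldehyde only, with no attack on the C8 ketone or C1 acetate and no enolisation at C4, which the low basicity and aldehyde preference of organochromium reagents secure, and it needs cyclisation to outrun oligomerisation, which high dilution and the preorganised Z arm secure.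

Step 18
Reactants: 41 4-hydroxybenzoic acid; 42 tert-butyldimethylsilyl chloride
Product: 44 4-(tert-butyldimethylsilyloxy)benzoic acid, via bis-silylated benzoate 43 (not isolated)
Conditions: TBSCl (2.5 equiv), imidazole, DMF, rt; then THF/H2O/AcOH, rt
Reagents that add atoms: tert-butyldimethylsilyl chloride, CC(C)(C)[Si](C)(C)Cl
Why: Exhaustive silylation followed by selective hydrolysis of the labile silyl ester should leave the phenolic silyl ether in place.

Step 19
Reactants: 40 bicyclic γ-hydroxy enone; 44 4-(tert-butyldimethylsilyloxy)benzoic acid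
Product: 46 fully protected C5 ester, via mixed anhydride 45 (not isolated)
Conditions: 2,4,6-Cl3C6H2COCl, Et3N, THF, rt; then 40, DMAP, toluene, rt
Reagents that add atoms: 4-(tert-butyldimethylsilyloxy)benzoic acid, OC(=O)c1ccc(O[Si](C)(C)C(C)(C)C)cc1
Why: Yamaguchi esterification: DMAP transfers the aroyl group from the mixed anhydride to the equatorial C5 alcohol, which is the only free hydroxyl, with retention at C5.

Step 20
Reactants: 46 fully protected C5 ester
Product: 47 target, (1S,3R,3aR,4R,8aS)-1-acetoxy-3-hydroxy-3-isopropyl-6,8a-dimethyl-7-oxo-1,2,3,3a,4,7,8,8a-octahydroazulen-4-yl 4-hydroxybenzoate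
Conditions: HF·pyridine, THF/pyridine, 0 °C → rt
Reagents that add atoms: none
Why: Fluoride cleavage of the tertiary triethylsilyl ether and the aryl silyl ether under mildly acidic conditions should avoid base-induced acyl migration or epimerisation in the γ-acyloxy enone.

Compound list
1 | (S)-4-(tert-butyldimethylsilyloxy)cyclopent-2-en-1-one | O=C1C=C[C@@H](O[Si](C)(C)C(C)(C)C)C1 | starting material
2 | iodine | II | starting material
3 | (S)-4-(tert-butyldimethylsilyloxy)-2-iodocyclopent-2-en-1-one | O=C1C(I)=C[C@@H](O[Si](C)(C)C(C)(C)C)C1 | intermediate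
4 | methylzinc chloride | C[Zn]Cl | starting material
5 | (S)-4-(tert-butyldimethylsilyloxy)-2-methylcyclopent-2-en-1-one (C1 ketone, C10=C4, 3α-OTBS) | CC1=C[C@@H](O[Si](C)(C)C(C)(C)C)CC1=O | intermediate
6 | vinylmagnesium bromide | C=C[Mg]Br | starting material
7 | chlorotrimethylsilane | C[Si](C)(C)Cl | starting material
8 | ring A silyl enol ether (C1–OSiMe3, C1=C10 with methyl on C10, 4β-vinyl, 3α-OTBS) | C[Si](C)(C)OC1=C(C)[C@H](C=C)[C@@H](O[Si](C)(C)C(C)(C)C)C1 | intermediate
9 | prenyl bromide (1-bromo-3-methylbut-2-ene) | CC(C)=CCBr | starting material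
10 | lithium enolate of 8 (C1–OLi, C1=C10) | [Li]OC1=C(C)[C@H](C=C)[C@@H](O[Si](C)(C)C(C)(C)C)C1 | intermediate
11 | β-silyloxy ketone (C1 ketone, 10β-methyl, 10α-prenyl, 4β-vinyl, 3α-OTBS) | O=C1C[C@H](O[Si](C)(C)C(C)(C)C)[C@@H](C=C)[C@]1(C)CC=C(C)C | intermediate
12 | (4R,5S)-5-methyl-5-(3-methylbut-2-en-1-yl)-4-vinylcyclopent-2-en-1-one (C1 ketone, C2=C3, 4β-vinyl, 10β-methyl, 10α-prenyl) | O=C1C=C[C@@H](C=C)[C@]1(C)CC=C(C)C | intermediate
13 | isopropylmagnesium chloride | CC(C)[Mg]Cl | starting material
14 | ring A silyl enol ether (C1–OSiMe3, C1=C2, 3α-isopropyl, 4β-vinyl, 10β-methyl, 10α-prenyl) | C[Si](C)(C)OC1=C[C@H](C(C)C)[C@@H](C=C)[C@]1(C)CC=C(C)C | intermediate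
15 | (4R,5S)-3-isopropyl-5-methyl-5-(3-methylbut-2-en-1-yl)-4-vinylcyclopent-2-en-1-one (C1 ketone, C2=C3 with isopropyl on C3) | O=C1C=C(C(C)C)[C@@H](C=C)[C@]1(C)CC=C(C)C | intermediate
16 | hydrogen peroxide | OO | starting material
17 | 2α,3α-epoxy ketone (C1 ketone, epoxide oxygen α on C2 and C3, 3β-isopropyl, 4β-vinyl, 10β-methyl, 10α-prenyl) | O=C1[C@@H]2O[C@]2(C(C)C)[C@@H](C=C)[C@]1(C)CC=C(C)C | intermediate
18 | β-hydroxy ketone (C1 ketone, 3α-hydroxy, 3β-isopropyl, 4β-vinyl, 10β-methyl, 10α-prenyl) | O=C1C[C@@](O)(C(C)C)[C@@H](C=C)[C@]1(C)CC=C(C)C | intermediate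
19 | anti diol (1β-hydroxy, 3α-hydroxy, 3β-isopropyl, 4β-vinyl, 10β-methyl, 10α-prenyl cyclopentane) | O[C@H]1C[C@@](O)(C(C)C)[C@@H](C=C)[C@]1(C)CC=C(C)C | intermediate
20 | triethylsilyl trifluoromethanesulfonate | CC[Si](CC)(CC)OS(=O)(=O)C(F)(F)F | starting material
21 | C1 trimethylsilyl ether of 19 | C[Si](C)(C)O[C@H]1C[C@@](O)(C(C)C)[C@@H](C=C)[C@]1(C)CC=C(C)C | intermediate
22 | mixed bis-silyl ether of 19 (C1–OSiMe3, C3–OSiEt3) | C[Si](C)(C)O[C@H]1C[C@@](O[Si](CC)(CC)CC)(C(C)C)[C@@H](C=C)[C@]1(C)CC=C(C)C | intermediate
23 | C3 triethylsilyl ether of 19 (1β-OH free) | O[C@H]1C[C@@](O[Si](CC)(CC)CC)(C(C)C)[C@@H](C=C)[C@]1(C)CC=C(C)C | intermediate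
24 | 3-chloroperbenzoic acid | OOC(=O)c1cccc(Cl)c1 | starting material
25 | prenyl epoxide of 23 (2,2-dimethyloxirane on C9, C8 epimers) | O[C@H]1C[C@@](O[Si](CC)(CC)CC)(C(C)C)[C@@H](C=C)[C@]1(C)CC2OC2(C)C | intermediate
26 | C8 aldehyde (10α-CH2CHO arm, 1β-OH, 3α-OSiEt3, 4β-vinyl) | O[C@H]1C[C@@](O[Si](CC)(CC)CC)(C(C)C)[C@@H](C=C)[C@]1(C)CC=O | intermediate
27 | ethynylmagnesium bromide | C#C[Mg]Br | starting material
28 | propargylic alcohol (10α-CH2CH(OH)C≡CH arm, C8 epimers) | O[C@H]1C[C@@](O[Si](CC)(CC)CC)(C(C)C)[C@@H](C=C)[C@]1(C)CC(O)C#C | intermediate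
29 | methylmagnesium bromide | C[Mg]Br | starting material
30 | alkenylmagnesium chelate (C6–MgBr cis to the C8 alkoxide, C1 and C8 as bromomagnesium alkoxides) | Br[Mg]O[C@H]1C[C@@](O[Si](CC)(CC)CC)(C(C)C)[C@@H](C=C)[C@]1(C)CC(O[Mg]Br)/C(C)=C\[Mg]Br | intermediate
31 | (Z)-iodo allylic alcohol (10α-CH2CH(OH)C(CH3)=CHI arm, iodine cis to C8, C8 epimers, 1β-OH) | O[C@H]1C[C@@](O[Si](CC)(CC)CC)(C(C)C)[C@@H](C=C)[C@]1(C)CC(O)/C(C)=C\I | intermediate
32 | (Z)-β-iodo enone (10α-CH2COC(CH3)=CHI arm, 1β-OH, 3α-OSiEt3, 4β-vinyl) | O[C@H]1C[C@@](O[Si](CC)(CC)CC)(C(C)C)[C@@H](C=C)[C@]1(C)CC(=O)/C(C)=C\I | intermediate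
33 | acetic anhydride | CC(=O)OC(C)=O | starting material
34 | C1 acetate of 32 | CC(=O)O[C@H]1C[C@@](O[Si](CC)(CC)CC)(C(C)C)[C@@H](C=C)[C@]1(C)CC(=O)/C(C)=C\I | intermediate
35 | ozone | [O-][O+]=O | starting material
36 | ozonide of 34 (1,2,4-trioxolane on C4) | CC(=O)O[C@H]1C[C@@](O[Si](CC)(CC)CC)(C(C)C)[C@@H](C2OCOO2)[C@]1(C)CC(=O)/C(C)=C\I | intermediate
37 | ring A aldehyde: 1β-acetoxy, 3α-triethylsilyloxy, 3β-isopropyl, 4β-formyl, 10β-methyl, 10α-[(Z)-4-iodo-3-methyl-2-oxobut-3-enyl]cyclopentane | CC(=O)O[C@H]1C[C@@](O[Si](CC)(CC)CC)(C(C)C)[C@@H](C=O)[C@]1(C)CC(=O)/C(C)=C\I | intermediate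
38 | vinylchromium species (C6–CrCl2 in place of C6–I of 37) | CC(=O)O[C@H]1C[C@@](O[Si](CC)(CC)CC)(C(C)C)[C@@H](C=O)[C@]1(C)CC(=O)/C(C)=C\[Cr](Cl)Cl | intermediate
39 | chromium alkoxide of 40 (C5–O–CrCl2) | CC(=O)O[C@H]1C[C@@](O[Si](CC)(CC)CC)(C(C)C)[C@H]2[C@H](O[Cr](Cl)Cl)C=C(C)C(=O)C[C@]12C | intermediate
40 | bicyclic γ-hydroxy enone: trans-fused hydroazulenone with 1β-acetoxy, 3α-triethylsilyloxy, 3β-isopropyl, 4α-H, 5α-hydroxy, C6=C7 with methyl on C7, C8 ketone, 10β-methyl | CC(=O)O[C@H]1C[C@@](O[Si](CC)(CC)CC)(C(C)C)[C@H]2[C@H](O)C=C(C)C(=O)C[C@]12C | intermediate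
41 | 4-hydroxybenzoic acid | OC(=O)c1ccc(O)cc1 | starting material
42 | tert-butyldimethylsilyl chloride | CC(C)(C)[Si](C)(C)Cl | starting material
43 | tert-butyldimethylsilyl 4-(tert-butyldimethylsilyloxy)benzoate | CC(C)(C)[Si](C)(C)OC(=O)c1ccc(O[Si](C)(C)C(C)(C)C)cc1 | intermediate
44 | 4-(tert-butyldimethylsilyloxy)benzoic acid | OC(=O)c1ccc(O[Si](C)(C)C(C)(C)C)cc1 | intermediate
45 | 4-(tert-butyldimethylsilyloxy)benzoic 2,4,6-trichlorobenzoic anhydride | CC(C)(C)[Si](C)(C)Oc1ccc(cc1)C(=O)OC(=O)c1c(Cl)cc(Cl)cc1Cl | intermediate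
46 | protected target: C5 4-(tert-butyldimethylsilyloxy)benzoate of 40 (C3 triethylsilyl ether retained) | CC(=O)O[C@H]1C[C@@](O[Si](CC)(CC)CC)(C(C)C)[C@H]2[C@H](OC(=O)c3ccc(O[Si](C)(C)C(C)(C)C)cc3)C=C(C)C(=O)C[C@]12C | intermediate
47 | target: (1S,3R,3aR,4R,8aS)-1-acetoxy-3-hydroxy-3-isopropyl-6,8a-dimethyl-7-oxo-1,2,3,3a,4,7,8,8a-octahydroazulen-4-yl 4-hydroxybenzoate | CC(=O)O[C@H]1C[C@@](O)(C(C)C)[C@H]2[C@H](OC(=O)c3ccc(O)cc3)C=C(C)C(=O)C[C@]12C | target

Total steps: 20. Longest linear sequence: 19 steps (steps 1 to 17, then 19 and 20; step 18 prepares the acid separately).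

Steps most likely to fail

Step 17. The addition to the C5 aldehyde may proceed with insufficient facial selectivity, the oxygen ending on the β face syn to the C10 methyl group. The fallback sets out from 37: the cyclisation is run as in step 17 and the C5-epimeric alcohol F1 is esterified with acid 44 under Mitsunobu conditions (PPh3, diisopropyl azodicarboxylate, toluene, 0 °C → rt). This forms the aroyl ester with inversion at C5 and returns to the route at 46.

Step 7. Attack of hydroperoxide at the hindered C3 may be slow, so that base-induced deprotonation at C4 (epimerisation or alkene migration) competes, or the two faces may not be well differentiated. The fallback sets out from 15 and replaces steps 7 and 8. Copper-catalysed conjugate borylation (bis(pinacolato)diboron, CuCl, bis[2-(diphenylphosphino)phenyl] ether, NaOt-Bu, MeOH, THF, rt) should give the tertiary boronate F2, with the bulky copper–boryl reagent adding anti to the vinyl group. Oxidation with NaBO3·4H2O in THF/H2O, with retention at C3, returns to the route at 18.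

Step 9. Exchange of the hindered tertiary alcohol onto boron may be too slow, so that hydride is not delivered intramolecularly and the ketone either survives or is reduced from the β face. The fallback sets out from 18 and relies on catalyst control instead of substrate direction. Corey–Bakshi–Shibata reduction with (R)-1-methyl-3,3-diphenyltetrahydro-1H,3H-pyrrolo[1,2-c][1,3,2]oxazaborole and BH3·SMe2 in THF at −20 °C, with the quaternary C10 side acting as the large group, should give the 1β-alcohol. It returns to the route at 19 and makes no new compound (F0).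

Further compounds
F1 | step 17 | C5-epimeric alcohol (5β-hydroxy epimer of 40) | CC(=O)O[C@H]1C[C@@](O[Si](CC)(CC)CC)(C(C)C)[C@H]2[C@@H](O)C=C(C)C(=O)C[C@]12C
F2 | step 7 | tertiary boronate (C1 ketone, 3α-pinacolatoboryl, 3β-isopropyl, 4β-vinyl, 10β-methyl, 10α-prenyl) | O=C1C[C@@](B2OC(C)(C)C(C)(C)O2)(C(C)C)[C@@H](C=C)[C@]1(C)CC=C(C)C
F0 | step 9 | none | none
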